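**Retrosynthetic overview**
1. The plan rests on C13, the fully substituted carbinol carbon of the γ-lactone (ring C). It bears oxygen and three different carbon arms: C12 (towards ring B), C14 and C16 (both in ring C).
2. Ring C comes from lactonisation of 16-OH onto a C15 acid. The acid comes from ozonolysis of a C14–C15 allyl arm, and the 13,16-diol from retentive oxidation of a C13–B and a C16–Si bond.
3. C13–C16 and C14–C15 are made together in one palladium-catalysed three-component coupling of a C13 alkenyl boronate, an oxidisable silylmethyl Grignard reagent and vinyl bromide.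
4. The 6β-hydroxy-8-en-7-one of ring B comes from a 7-ene by C6 allylic oxidation, α-face hydride delivery and singlet-oxygen transposition. The 7-ene boronate comes from sclareol in five steps.
5. Rings A and B (with C5 and C10) are taken preformed from sclareol. Ring C is the only ring made, and it is closed in the last step.

Key step: step 7

Remark on numbering: target (labdane) numbering is used throughout. The methyl carbon of the C13 ketones becomes C14, the silylmethyl carbon is C16, and the inner vinyl carbon is C15. α/β refer to the usual drawing with C20 β.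
Remark on the ligand: the route is drawn for the ligand antipode that places palladium on the Re face of C13. Both antipodes are commercial, and the correct one would be fixed in a trial run.

**Step 1**
Reactants: 1 (−)-sclareol
Product: 2 8α-hydroxy-14,15-dinorlabdan-13-one
Conditions: KMnO4, acetone/H2O, 0 °C → rt
Reagents that add atoms: none
Why: Permanganate cleavage of a vinyl carbinol oxidises the only C=C and then severs the C13–C14 bond next to the tertiary hydroxyl, so C13 is left as a methyl ketone while the tertiary 8α-OH and C5, C8, C9 and C10 are untouched.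

**Step 2**
Reactants: 2 8α-hydroxy-14,15-dinorlabdan-13-one
Product: 4 14,15-dinorlabd-8(17)-en-13-one, via chlorosulfite 3 (not isolated)
Conditions: SOCl2, pyridine, CH2Cl2, −78 → −20 °C
Reagents that add atoms: none
Why: This is an E2-type dehydration of a tertiary alcohol in which the equatorial 8α leaving group has no antiperiplanar ring hydrogen, so the proton is taken mainly from the freely rotating C17 methyl group; the cold basic medium suppresses cyclisation of the hydroxy ketone to its enol ether and acid-driven drift to the 8(9)-alkene, and any 7-ene formed alongside is the product of the next step and is carried along.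

**Step 3**
Reactants: 4 14,15-dinorlabd-8(17)-en-13-one
Product: 5 14,15-dinorlabd-7-en-13-one
Conditions: Co(C32H46N2O2)Cl, the chlorocobalt complex of N,N'-bis(3,5-di-tert-butylsalicylidene)ethane-1,2-diamine (5 mol %), PhSiH3 (10 mol %), benzene, rt
Reagents that add atoms: none
Why: In this cobalt-hydride hydrogen-atom-transfer (MHAT) isomerisation a hydrogen atom adds to C17, the bulky cobalt partner takes back the exposed C7–H rather than the C9–H wedged between C10 and the side chain, and the trisubstituted product does not re-enter the cycle, so the 7-ene should accumulate with C9 unchanged.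

**Step 4**
Reactants: 5 14,15-dinorlabd-7-en-13-one
Product: 7 13-(trifluoromethylsulfonyloxy)-15,16-dinorlabda-7,13(14)-diene, via potassium enolate 6 (not isolated)
Conditions: KHMDS, THF, −78 °C; PhNTf2, −78 → 0 °C
Reagents that add atoms: N-phenylbis(trifluoromethanesulfonimide), O=S(=O)(C(F)(F)F)N(c1ccccc1)S(=O)(=O)C(F)(F)F
Why: In this kinetic enolisation and O-triflation the bulky amide removes a proton from the unhindered methyl group rather than from C12 at −78 °C, and PhNTf2 traps the terminal enolate on oxygen.

**Step 5**
Reactants: 7 13-(trifluoromethylsulfonyloxy)-15,16-dinorlabda-7,13(14)-diene; 8 bis(pinacolato)diboron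
Product: 9 13-(4,4,5,5-tetramethyl-1,3,2-dioxaborolan-2-yl)-15,16-dinorlabda-7,13(14)-diene
Conditions: Pd(dppf)Cl2 (5 mol %), KOAc, 1,4-dioxane, 80 °C
Reagents that add atoms: bis(pinacolato)diboron 8, CC1(C)OB(OC1(C)C)B1OC(C)(C)C(C)(C)O1
Why: In this Miyaura borylation of an alkenyl triflate, oxidative addition into C–OTf, acetate-assisted transmetallation from B2pin2 and reductive elimination put boron on C13 with the 1,1-disubstituted alkene in place, and the ring alkene is a spectator.

**Step 6**
Reactants: 10 (chloromethyl)isopropoxydimethylsilane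
Product: 11 (isopropoxydimethylsilyl)methylmagnesium chloride
Conditions: Mg turnings, THF, 40 °C → rt
Reagents that add atoms: magnesium, [Mg]
Why: Grignard formation from an α-chloromethylsilane is the standard preparation of this hydroxymethyl-anion equivalent, and the bulky isopropoxy group shields silicon from attack by the reagent itself.

**Step 7**
Reactants: 9 13-(pinacolatoboryl)-15,16-dinorlabda-7,13(14)-diene; 11 (isopropoxydimethylsilyl)methylmagnesium chloride; 12 vinyl bromide
Product: 14 (13R)-16-(isopropoxydimethylsilyl)-15-methylidene-13-(4,4,5,5-tetramethyl-1,3,2-dioxaborolan-2-yl)labd-7-ene, via boron ate complex 13 (not isolated)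
Conditions: 9 + 11, THF, 0 °C → rt; NaOTf, DMSO; Pd(OAc)2 (5 mol %), 1,1'-bis[bis(3,5-dimethylphenyl)phosphino]-2,2'-bis[α-(dimethylamino)benzyl]ferrocene (MandyPhos type, single antipode, 6 mol %), vinyl bromide (1 M in THF), 50 °C, sealed tube; crude product filtered and used directly
Reagents that add atoms: (isopropoxydimethylsilyl)methylmagnesium chloride 11, CC(C)O[Si](C)(C)C[Mg]Cl; vinyl bromide 12, C=CBr
Why: Proposed new method: Oxidative addition of vinyl bromide to the zerovalent palladium–diphosphine complex and removal of bromide by NaOTf give a cationic vinylpalladium species that binds the C13=C14 alkene of ate complex 13; this triggers a 1,2-metallate shift in which C16 moves from boron to C13 anti to palladium, palladium ends on C14, and reductive elimination joins C14 to C15. The closest known reaction type is the palladium-catalysed enantioselective conjunctive cross-coupling of α-substituted alkenylboron ate complexes with aryl and alkenyl electrophiles to tertiary boronic esters, including Grignard-derived ate complexes run with NaOTf; the α-silyl migrating group has not been shown. No ring is closed. The one new stereocentre, C13, is set by the chiral ferrocenyl diphosphine, which must hold palladium on the Re face of C13 so that C16 arrives on the Si face (priorities C12 > C14 > B), the resident centres C5, C9 and C10 being too remote to interfere. The step needs the metallate shift to beat direct transfer of a carbon group from boron to palladium (Suzuki-type); this is helped by four-coordinate boron carrying only one migratable carbon group, and the alkylpalladium intermediate cannot undergo β-hydride elimination because C13 is fully substituted. The hindered trisubstituted C7=C8 alkene does not bind palladium, and migration to the boron-bearing carbon fixes the regiochemistry.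

**Step 8**
Reactants: 14 tertiary boronic ester
Product: 15 (13S)-15-methylidenelabd-7-ene-13,16-diol
Conditions: 30% aq H2O2, KF, KHCO3, THF/MeOH, rt → 40 °C
Reagents that add atoms: hydrogen peroxide, OO
Why: Boronate oxidation and Tamao–Fleming oxidation run in one pot, since hydroperoxide adds to boron and to fluoride-activated silicon and each carbon migrates to oxygen with retention, so C13 keeps its configuration; the buffered medium is the one in which β-hydroxysilanes give 1,2-diols rather than Peterson elimination.

**Step 9**
Reactants: 15 (13S)-15-methylidenelabd-7-ene-13,16-diol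
Product: 16 (13S)-13,16-(isopropylidenedioxy)-15-methylidenelabd-7-ene
Conditions: Me2C(OMe)2, PPTS (cat.), CH2Cl2, rt
Reagents that add atoms: 2,2-dimethoxypropane, COC(C)(C)OC
Why: Acid-catalysed transketalisation closes a five-membered dioxolane on the 1,2-diol, which masks both hydroxyls against the chromium oxidant, the hydride and the silylating agent of the next steps without touching C13.

**Step 10**
Reactants: 16 acetonide
Product: 17 (13S)-13,16-(isopropylidenedioxy)-15-methylidenelabd-7-en-6-one
Conditions: CrO3, 3,5-dimethylpyrazole, CH2Cl2, −20 °C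
Reagents that add atoms: chromium trioxide, O=[Cr](=O)=O
Why: Allylic oxidation with the CrO3–3,5-dimethylpyrazole complex should attack C6, the only allylic methylene of the electron-rich ring alkene, as is established for drim-7-enes and labd-7-enes, while the monosubstituted alkene (its allylic C14 sits next to quaternary C13) and the acetonide should be left alone.

**Step 11**
Reactants: 17 7-en-6-one
Product: 18 (13S)-13,16-(isopropylidenedioxy)-15-methylidenelabd-7-en-6β-ol
Conditions: LiAlH4, Et2O, −20 → 0 °C
Reagents that add atoms: none
Why: In this 1,2-hydride reduction of an enone the β face of the C6 carbonyl is screened by the axial methyl groups on C4 and C10, so hydride enters from the α face and sets the axial 6β-OH.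

**Step 12**
Reactants: 18 6β-alcohol
Product: 19 (13S)-6β-(triethylsilyloxy)-13,16-(isopropylidenedioxy)-15-methylidenelabd-7-ene
Conditions: TESOTf, 2,6-lutidine, CH2Cl2, −78 → −20 °C
Reagents that add atoms: triethylsilyl triflate, CC[Si](CC)(CC)OS(=O)(=O)C(F)(F)F
Why: Silylation of a hindered axial alcohol with a silyl triflate and a non-nucleophilic base gives an ether that removes hydroxyl direction of singlet oxygen to the β face, adds bulk to that face, and comes off in the final acid step.

**Step 13**
Reactants: 19 silyl ether
Product: 22 (13S)-6β-(triethylsilyloxy)-13,16-(isopropylidenedioxy)-15-methylidenelabd-8-en-7-one, via 7α-hydroperoxide 20 (not isolated), via 7α-peroxyacetate 21 (not isolated)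
Conditions: O2, tetraphenylporphyrin (cat.), visible light, CH2Cl2, 0 °C; then Ac2O, pyridine, DMAP (cat.), 0 °C → rt
Reagents that add atoms: dioxygen, O=O
Why: In this Schenck ene reaction followed by Kornblum–DeLaMare-type dehydration, singlet oxygen reaches the trisubstituted alkene from the open α face (C20 and the silyloxy group block the β face), bonds to C7 and takes the pseudo-axial 9α-H, since 6α-H lies in the alkene plane and cannot be abstracted; the alkene therefore moves to C8=C9, loss of acetate and 7-H gives the enone, and the monosubstituted alkene is too electron-poor to react.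

**Step 14**
Reactants: 22 8-en-7-one
Product: 24 (13S)-6β-(triethylsilyloxy)-13,16-(isopropylidenedioxy)-7-oxolabd-8-en-15-al, via ozonide 23 (not isolated)
Conditions: O3 (1 equiv, titrated solution), CH2Cl2, −78 °C; PPh3, −78 °C → rt
Reagents that add atoms: ozone, [O-][O+]=O
Why: In this chemoselective ozonolysis (Criegee mechanism) the monosubstituted alkene reacts far faster with electrophilic ozone than the electron-poor, tetrasubstituted and hindered C8=C9 of the enone, so one equivalent should remove only the terminal CH2 and leave C15 as the aldehyde.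

**Step 15**
Reactants: 24 aldehyde
Product: 25 (13S)-6β-(triethylsilyloxy)-13,16-(isopropylidenedioxy)-7-oxolabd-8-en-15-oic acid
Conditions: NaClO2, NaH2PO4, 2-methyl-2-butene, t-BuOH/H2O, rt
Reagents that add atoms: sodium chlorite, [Na+].[O-]Cl=O
Why: The Pinnick oxidation acts on the aldehyde only, and its weakly acidic buffer avoids β-elimination of the C13 oxygen and enolisation at C6.

**Step 16**
Reactants: 25 acid
Product: 27 (13S)-6β,13-dihydroxy-7-oxolabd-8-en-15,16-olide (CNP0324736.2), via trihydroxy acid 26 (not isolated)
Conditions: 1 M aq HCl, THF, rt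
Reagents that add atoms: none
Why: Acid hydrolysis of the acetonide and the triethylsilyl ether frees the 13,16-diol and 6β-OH, and the primary 16-OH then closes ring C on the C15 acid by 5-exo-trig lactonisation (the 13-OH could only form a four-membered ring), with no stereocentre touched.

**Compound list**
1 | (−)-sclareol, (13R)-labd-14-ene-8α,13-diol | C=C[C@](C)(O)CC[C@H]1[C@](C)(O)CC[C@H]2C(C)(C)CCC[C@]12C | starting material
2 | 8α-hydroxy-14,15-dinorlabdan-13-one | CC(=O)CC[C@H]1[C@](C)(O)CC[C@H]2C(C)(C)CCC[C@]12C | intermediate
3 | 8α-chlorosulfite of 2 | CC(=O)CC[C@H]1[C@](C)(OS(=O)Cl)CC[C@H]2C(C)(C)CCC[C@]12C | intermediate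
4 | 14,15-dinorlabd-8(17)-en-13-one | CC(=O)CC[C@H]1C(=C)CC[C@H]2C(C)(C)CCC[C@]12C | intermediate
5 | 14,15-dinorlabd-7-en-13-one | CC(=O)CC[C@H]1C(C)=CC[C@H]2C(C)(C)CCC[C@]12C | intermediate
6 | terminal potassium enolate of 5 | C=C([O-])CC[C@H]1C(C)=CC[C@H]2C(C)(C)CCC[C@]12C.[K+] | intermediate
7 | 13-(trifluoromethylsulfonyloxy)-15,16-dinorlabda-7,13(14)-diene | C=C(OS(=O)(=O)C(F)(F)F)CC[C@H]1C(C)=CC[C@H]2C(C)(C)CCC[C@]12C | intermediate
8 | bis(pinacolato)diboron | CC1(C)OB(OC1(C)C)B1OC(C)(C)C(C)(C)O1 | starting material
9 | 13-(pinacolatoboryl)-15,16-dinorlabda-7,13(14)-diene | C=C(CC[C@H]1C(C)=CC[C@H]2C(C)(C)CCC[C@]12C)B1OC(C)(C)C(C)(C)O1 | intermediate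
10 | (chloromethyl)isopropoxydimethylsilane | CC(C)O[Si](C)(C)CCl | starting material
11 | (isopropoxydimethylsilyl)methylmagnesium chloride | CC(C)O[Si](C)(C)C[Mg]Cl | intermediate
12 | vinyl bromide | C=CBr | starting material
13 | chloromagnesium salt of the boron ate complex from 9 and 11 | C=C(CC[C@H]1C(C)=CC[C@H]2C(C)(C)CCC[C@]12C)[B-]1(C[Si](C)(C)OC(C)C)OC(C)(C)C(C)(C)O1.[Mg+2].[Cl-] | intermediate
14 | (13R)-16-(isopropoxydimethylsilyl)-15-methylidene-13-(pinacolatoboryl)labd-7-ene | C=CC[C@](C[Si](C)(C)OC(C)C)(CC[C@H]1C(C)=CC[C@H]2C(C)(C)CCC[C@]12C)B1OC(C)(C)C(C)(C)O1 | intermediate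
15 | (13S)-15-methylidenelabd-7-ene-13,16-diol | C=CC[C@](CO)(CC[C@H]1C(C)=CC[C@H]2C(C)(C)CCC[C@]12C)O | intermediate
16 | (13S)-13,16-(isopropylidenedioxy)-15-methylidenelabd-7-ene | C=CC[C@@]1(CC[C@H]2C(C)=CC[C@H]3C(C)(C)CCC[C@]23C)COC(C)(C)O1 | intermediate
17 | (13S)-13,16-(isopropylidenedioxy)-15-methylidenelabd-7-en-6-one | C=CC[C@@]1(CC[C@H]2C(C)=CC(=O)[C@H]3C(C)(C)CCC[C@]23C)COC(C)(C)O1 | intermediate
18 | (13S)-13,16-(isopropylidenedioxy)-15-methylidenelabd-7-en-6β-ol | C=CC[C@@]1(CC[C@H]2C(C)=C[C@@H](O)[C@H]3C(C)(C)CCC[C@]23C)COC(C)(C)O1 | intermediate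
19 | 6β-triethylsilyl ether of 18 | C=CC[C@@]1(CC[C@H]2C(C)=C[C@@H](O[Si](CC)(CC)CC)[C@H]3C(C)(C)CCC[C@]23C)COC(C)(C)O1 | intermediate
20 | 7α-hydroperoxy-8-ene from 19 | C=CC[C@@]1(CCC2=C(C)[C@H](OO)[C@@H](O[Si](CC)(CC)CC)[C@H]3C(C)(C)CCC[C@]23C)COC(C)(C)O1 | intermediate
21 | 7α-peroxyacetate of 20 | C=CC[C@@]1(CCC2=C(C)[C@H](OOC(C)=O)[C@@H](O[Si](CC)(CC)CC)[C@H]3C(C)(C)CCC[C@]23C)COC(C)(C)O1 | intermediate
22 | (13S)-6β-(triethylsilyloxy)-13,16-(isopropylidenedioxy)-15-methylidenelabd-8-en-7-one | C=CC[C@@]1(CCC2=C(C)C(=O)[C@@H](O[Si](CC)(CC)CC)[C@H]3C(C)(C)CCC[C@]23C)COC(C)(C)O1 | intermediate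
23 | 1,2,4-trioxolane (ozonide) of the terminal alkene of 22, C15 epimers | C1OOC(O1)C[C@@]2(CCC3=C(C)C(=O)[C@@H](O[Si](CC)(CC)CC)[C@H]4C(C)(C)CCC[C@]34C)COC(C)(C)O2 | intermediate
24 | (13S)-6β-(triethylsilyloxy)-13,16-(isopropylidenedioxy)-7-oxolabd-8-en-15-al | O=CC[C@@]1(CCC2=C(C)C(=O)[C@@H](O[Si](CC)(CC)CC)[C@H]3C(C)(C)CCC[C@]23C)COC(C)(C)O1 | intermediate
25 | (13S)-6β-(triethylsilyloxy)-13,16-(isopropylidenedioxy)-7-oxolabd-8-en-15-oic acid | OC(=O)C[C@@]1(CCC2=C(C)C(=O)[C@@H](O[Si](CC)(CC)CC)[C@H]3C(C)(C)CCC[C@]23C)COC(C)(C)O1 | intermediate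
26 | (13S)-6β,13,16-trihydroxy-7-oxolabd-8-en-15-oic acid | OC(=O)C[C@](CO)(CCC1=C(C)C(=O)[C@@H](O)[C@H]2C(C)(C)CCC[C@]12C)O | intermediate
27 | (13S)-6β,13-dihydroxy-7-oxolabd-8-en-15,16-olide | CC1=C(CC[C@@]2(O)COC(=O)C2)[C@@]2(C)CCCC(C)(C)[C@@H]2[C@H](O)C1=O | target

**Step count**
Total step count: 16. Longest linear sequence: 15 (steps 1–5 and 7–16). Step 6 is a one-step side branch.

**Steps most likely to fail**

1. Step 7. The silylmethyl group may migrate so slowly that direct transfer of a carbon group from boron to palladium takes over. Ate formation from a Grignard reagent and a hindered pinacol ester may also stay incomplete, halide may inhibit the catalyst, or the facial selectivity may be poor.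
 - The fallback builds C13 by known reactions and sets out from triflate 7.
 - Palladium-catalysed methoxycarbonylation (Pd(OAc)2, PPh3, CO, MeOH, Et3N, DMF) gives methyl 15-norlabda-7,13(14)-dien-16-oate F1.
 - DIBAL-H (CH2Cl2, −78 °C) reduces it to 15-norlabda-7,13(14)-dien-16-ol F2.
 - Sharpless asymmetric epoxidation (Ti(OiPr)4, D-(−)-diisopropyl tartrate, t-BuOOH, 4 Å sieves, CH2Cl2, −20 °C) sets C13 in (13R)-13,14-epoxy-15-norlabd-7-en-16-ol F3. The undirected ring alkene is left alone.
 - Vinylmagnesium bromide with catalytic CuI (THF, −40 → 0 °C) opens the epoxide at the unsubstituted C14. This comes back to the route at diol 15.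
 - A Payne shift of the alkoxide is degenerate here and does not erode C13.

2. Step 13. Hydrogen abstraction from the C17 methyl group may compete with abstraction of 9α-H, which would place the new alkene outside the ring.
 - The fallback sets out from silyl ether 19 and follows the classical limonene-to-carvone logic.
 - Nitrosyl chloride (from isoamyl nitrite and Me3SiCl, CH2Cl2, −20 °C) adds to the trisubstituted alkene in preference to the monosubstituted one. Nitrogen goes to C7 and chloride to C8, giving after tautomerisation the 8β-chloro-7-oxime F4.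
 - Warm pyridine removes HCl through the antiperiplanar 9α-H and gives the conjugated 8-en-7-one oxime F5.
 - Buffered reductive deoximation (TiCl3, NH4OAc, THF/H2O, rt) comes back to the route at enone 22.

3. Step 3. The hydrogen atom may be taken back from C9 as well as from C7, so that the alkene drifts to the tetrasubstituted position, or the hindered exocyclic alkene may engage the cobalt hydride too slowly.
 - The fallback sets out from 4 and replaces the radical pathway by a cationic one.
 - Catalytic p-TsOH in CH2Cl2 at rt protonates C17, and the C8 cation loses the more accessible 7-H.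
 - The reaction is stopped well before equilibration. The isomers are separated on AgNO3-impregnated silica, and recovered material is recycled.
 - This comes back to the route at ketone 5 without any new compound.

**Further compounds**
F1 | step 7 | methyl 15-norlabda-7,13(14)-dien-16-oate | C=C(CC[C@H]1C(C)=CC[C@H]2C(C)(C)CCC[C@]12C)C(=O)OC
F2 | step 7 | 15-norlabda-7,13(14)-dien-16-ol | C=C(CO)CC[C@H]1C(C)=CC[C@H]2C(C)(C)CCC[C@]12C
F3 | step 7 | (13R)-13,14-epoxy-15-norlabd-7-en-16-ol | OC[C@]1(CC[C@H]2C(C)=CC[C@H]3C(C)(C)CCC[C@]23C)CO1
F4 | step 13 | (13S)-8β-chloro-7-(hydroxyimino)-6β-(triethylsilyloxy)-13,16-(isopropylidenedioxy)-15-methylidenelabdane | C=CC[C@@]1(CC[C@H]2[C@@](C)(Cl)C(=NO)[C@@H](O[Si](CC)(CC)CC)[C@H]3C(C)(C)CCC[C@]23C)COC(C)(C)O1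
F5 | step 13 | oxime of enone 22 | C=CC[C@@]1(CCC2=C(C)C(=NO)[C@@H](O[Si](CC)(CC)CC)[C@H]3C(C)(C)CCC[C@]23C)COC(C)(C)O1
F0 | step 3 | none | none
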